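Ring C is cut at O1–C2 and C3–C4. The atoms O1, C8a, C4a and C4 are treated as the heterodiene of a 4-methoxy ortho-quinone methide cation grown from a ring A salicylaldehyde, and C2–C3 as the vinyl group of a ring B styrene. A single chiral-acid-catalysed inverse-demand [4+2] addition should form both bonds, close ring C and fix C2, leaving C4 as a methyl ether one oxidation below the ketone. The precursor is a benzaldehyde that holds the 1,1-dimethylallyl group between two silyl ethers and has its only free hydroxyl para to that group, so O1 cannot be misplaced.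

Key step: step 7

Assumption: the sense of induction of the chiral acid cannot be predicted for this substrate pair. The route is written with whichever enantiomer of the acid furnishes the 2S product, as indicated by circular dichroism of the silylated flavanone.

Remarks on the design (TBS = tert-butyldimethylsilyl; C1–C6 number the benzaldehyde ring, flavanoid numbers are used from the cycloadduct on):
- **Placing the free hydroxyl.** A Claisen shift always uncovers the oxygen next to the new side chain, whereas O1 lies para to it. The two oxygens beside the formyl group are therefore silylated first. The shift then runs on a symmetric ether whose para carbon is blocked, and the less hindered silyl ether is removed afterwards.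
- **Choice of protecting group.** Aryl silyl ethers replace acetal-type groups. They tolerate catalytic strong acid with methanol. They also come off with buffered HF, so the end game needs no base (C2 racemises by ring opening) and no hot mineral acid (ortho phenol and vinyl group).

Step 1
Reactants: 1 2,4,6-trihydroxybenzaldehyde; 2 3-methylbut-2-en-1-ol (prenol)
Product: 3 2,6-dihydroxy-4-[(3-methylbut-2-en-1-yl)oxy]benzaldehyde
Conditions: PPh3 (1.05 equiv), DIAD (1.05 equiv), THF, 0 °C → rt
Reagents that add atoms: none
Why: Mitsunobu etherification alkylates the 4-OH, the most acidic hydroxyl and the only one not next to the formyl group, and because it runs without base it avoids the C-prenylation typical of phloroglucinol anions.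

Step 2
Reactants: 3 2,6-dihydroxy-4-[(3-methylbut-2-en-1-yl)oxy]benzaldehyde
Product: 4 2,6-bis[(tert-butyldimethylsilyl)oxy]-4-[(3-methylbut-2-en-1-yl)oxy]benzaldehyde
Conditions: TBSCl (2.6 equiv), imidazole (5 equiv), DMF, rt → 40 °C
Reagents that add atoms: tert-butyldimethylsilyl chloride, CC(C)(C)[Si](C)(C)Cl
Why: Routine imidazole-promoted phenol silylation caps both ortho hydroxyls, which keeps the ring symmetric (C3 and C5 equivalent) and puts a silyl group on the future 5-oxygen while that position is still unhindered.

Step 3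
Reactants: 4 2,6-bis[(tert-butyldimethylsilyl)oxy]-4-[(3-methylbut-2-en-1-yl)oxy]benzaldehyde
Product: 6 4-hydroxy-3-(2-methylbut-3-en-2-yl)-2,6-bis[(tert-butyldimethylsilyl)oxy]benzaldehyde, via ortho-dienone 5 (not isolated)
Conditions: PhNEt2, 185 °C, sealed tube, Ar
Reagents that add atoms: none
Why: Aromatic Claisen rearrangement: the [3,3] shift joins the tertiary prenyl carbon to C3 (identical with C5, so only one product is possible), dienone 5 enolises in the basic solvent, and a following Cope shift has no productive outlet because the para carbon carries the formyl group.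

Step 4
Reactants: 6 4-hydroxy-3-(2-methylbut-3-en-2-yl)-2,6-bis[(tert-butyldimethylsilyl)oxy]benzaldehyde
Product: 7 2-[(tert-butyldimethylsilyl)oxy]-4,6-dihydroxy-3-(2-methylbut-3-en-2-yl)benzaldehyde
Conditions: KHF2 (1.1 equiv), MeOH, 0 °C → rt, stopped at full conversion of 6
Reagents that add atoms: none
Why: Fluoride-induced cleavage of aryl silyl ethers responds to access to silicon, so the O6 silyl ether with H5 as neighbour should go first while the O2 silyl ether wedged between the formyl group and the quaternary carbon stays; the mildly acidic bifluoride forms no phenoxide.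

Step 5
Reactants: 7 2-[(tert-butyldimethylsilyl)oxy]-4,6-dihydroxy-3-(2-methylbut-3-en-2-yl)benzaldehyde
Product: 8 6-hydroxy-2,4-bis[(tert-butyldimethylsilyl)oxy]-3-(2-methylbut-3-en-2-yl)benzaldehyde
Conditions: TBSCl (1.05 equiv), imidazole (2.2 equiv), DMF, 0 °C → rt
Reagents that add atoms: tert-butyldimethylsilyl chloride, CC(C)(C)[Si](C)(C)Cl
Why: Chemoselective silylation: the 4-OH is free and more acidic, whereas the 6-OH is tied to the formyl oxygen by a strong hydrogen bond, the same bias that allows 4-O-protection of 2,4-dihydroxybenzaldehydes, so the only hydroxyl left is the one para to the side chain.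

Step 6
Reactants: 9 2-methoxy-4-vinylphenol
Product: 10 tert-butyl(4-ethenyl-2-methoxyphenoxy)dimethylsilane
Conditions: TBSCl (1.1 equiv), imidazole (2 equiv), CH2Cl2, 0 °C → rt
Reagents that add atoms: tert-butyldimethylsilyl chloride, CC(C)(C)[Si](C)(C)Cl
Why: Routine phenol silylation under non-acidic conditions that leave the polymerisable vinyl group alone, and the para silyloxy group keeps the alkene electron-rich.

Step 7
Reactants: 8 6-hydroxy-2,4-bis[(tert-butyldimethylsilyl)oxy]-3-(2-methylbut-3-en-2-yl)benzaldehyde; 10 tert-butyl(4-ethenyl-2-methoxyphenoxy)dimethylsilane; 11 trimethyl orthoformate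
Product: 14 (2S,4S)-4-methoxy-5,7-bis[(tert-butyldimethylsilyl)oxy]-2-{4-[(tert-butyldimethylsilyl)oxy]-3-methoxyphenyl}-6-(2-methylbut-3-en-2-yl)chromane, via dimethyl acetal 12 (not isolated), via methoxy ortho-quinone methide cation 13 (not isolated)
Conditions: imidodiphosphorimidate acid built from two homochiral 3,3'-bis[3,5-bis(trifluoromethyl)phenyl]-BINOL units with both nitrogen termini N-triflyl (5 mol %, enantiomer matched to the required 2S configuration), 11 (2 equiv), 5 Å MS, CH2Cl2, 0 °C, 1 h; then 10 (1.5 equiv) added slowly, −40 °C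
Reagents that add atoms: none
Why: Proposed new method: the acid first turns 8 and 11 into acetal 12 and then ionises it to cation 13, which stays paired with the confined chiral anion; the unsubstituted terminus of styrene 10 attacks C4 (C3–C4 bond) and the developing benzylic cation, stabilised by the para silyloxy group of ring B, is taken up by the free phenol oxygen (O1–C2 bond). The closest known reaction types are the achiral acid-promoted three-component [4+2] reaction of salicylaldehydes, orthoformates and styrenes, the chiral-acid-controlled cycloadditions of ortho-quinone methides, and the confined-acid Prins-type additions of plain styrenes to oxocarbenium ions; new is their combination on an intermolecular pair whose alkene has no hydrogen-bond handle. Ring C closes as an asynchronous inverse-demand hetero-Diels–Alder process whose last event is a 6-exo-trig attack of O1 on the quinone-methide-like C2 cation. C4 is set by the face of 13 that the anion leaves open, and C2 by an endo-type, chair-like closure with the aryl group equatorial inside the same ion pair, which should give the 2,4-cis (2S,4S) isomer. Regiochemistry follows from polarity (nucleophilic CH2 to electrophilic C4, oxygen to the benzylic carbon), O1 is unambiguous because the 6-OH of 8 is the only free hydroxyl, and the unactivated monosubstituted vinyl group of the side chain is far less nucleophilic than 10. Because C4 is erased later, diastereomers are separated here and each is assayed for its C2 configuration: a C4 epimer formed by re-ionisation of the methoxy group converges in step 8, whereas an exo-derived isomer would carry 2R.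

Step 8
Reactants: 14 (2S,4S)-4-methoxy-5,7-bis[(tert-butyldimethylsilyl)oxy]-2-{4-[(tert-butyldimethylsilyl)oxy]-3-methoxyphenyl}-6-(2-methylbut-3-en-2-yl)chromane
Product: 16 (2S)-5,7-bis[(tert-butyldimethylsilyl)oxy]-2-{4-[(tert-butyldimethylsilyl)oxy]-3-methoxyphenyl}-6-(2-methylbut-3-en-2-yl)chroman-4-one, via C4 hemiketal 15 (not isolated)
Conditions: DDQ (1.5 equiv), CH2Cl2–pH 7 phosphate buffer (10:1), 0 °C → rt
Reagents that add atoms: water, O
Why: DDQ oxidation of an electron-rich benzylic methyl ether: hydride leaves C4, the only hydrogen-bearing benzylic position of the trioxygenated ring A and further activated by its own methoxy group, water adds to give hemiketal 15, which loses methanol; C2 is not involved and the side chain has no allylic hydrogen.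

Step 9
Reactants: 16 (2S)-5,7-bis[(tert-butyldimethylsilyl)oxy]-2-{4-[(tert-butyldimethylsilyl)oxy]-3-methoxyphenyl}-6-(2-methylbut-3-en-2-yl)chroman-4-one
Product: 17 (2S)-5,7-dihydroxy-2-(4-hydroxy-3-methoxyphenyl)-6-(2-methylbut-3-en-2-yl)chroman-4-one (CNP0279383.1)
Conditions: HF·pyridine (excess), pyridine, THF, 0 °C → rt; work-up with pH 6 buffer
Reagents that add atoms: none
Why: Fluoride desilylation with buffered HF frees all three phenols without base, so no phenoxide can open ring C by a retro-oxa-Michael reaction and racemise C2, and the medium is too weakly acidic to add the ortho phenols across the vinyl group or to cleave the aryl methyl ether.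

Compound list
1 | 2,4,6-trihydroxybenzaldehyde | O=Cc1c(O)cc(O)cc1O | starting material
2 | 3-methylbut-2-en-1-ol | CC(C)=CCO | starting material
3 | 2,6-dihydroxy-4-[(3-methylbut-2-en-1-yl)oxy]benzaldehyde | CC(C)=CCOc1cc(O)c(C=O)c(O)c1 | intermediate
4 | 2,6-bis[(tert-butyldimethylsilyl)oxy]-4-[(3-methylbut-2-en-1-yl)oxy]benzaldehyde | CC(C)=CCOc1cc(O[Si](C)(C)C(C)(C)C)c(C=O)c(O[Si](C)(C)C(C)(C)C)c1 | intermediate
5 | ortho-dienone, 2,6-bis[(tert-butyldimethylsilyl)oxy]-3-(2-methylbut-3-en-2-yl)-4-oxocyclohexa-1,5-diene-1-carbaldehyde (racemic, not isolated) | C=CC(C)(C)C1C(=O)C=C(O[Si](C)(C)C(C)(C)C)C(C=O)=C1O[Si](C)(C)C(C)(C)C | intermediate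
6 | 4-hydroxy-3-(2-methylbut-3-en-2-yl)-2,6-bis[(tert-butyldimethylsilyl)oxy]benzaldehyde | C=CC(C)(C)c1c(O)cc(O[Si](C)(C)C(C)(C)C)c(C=O)c1O[Si](C)(C)C(C)(C)C | intermediate
7 | 2-[(tert-butyldimethylsilyl)oxy]-4,6-dihydroxy-3-(2-methylbut-3-en-2-yl)benzaldehyde | C=CC(C)(C)c1c(O)cc(O)c(C=O)c1O[Si](C)(C)C(C)(C)C | intermediate
8 | 6-hydroxy-2,4-bis[(tert-butyldimethylsilyl)oxy]-3-(2-methylbut-3-en-2-yl)benzaldehyde | C=CC(C)(C)c1c(O[Si](C)(C)C(C)(C)C)cc(O)c(C=O)c1O[Si](C)(C)C(C)(C)C | intermediate
9 | 2-methoxy-4-vinylphenol | C=Cc1ccc(O)c(OC)c1 | starting material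
10 | tert-butyl(4-ethenyl-2-methoxyphenoxy)dimethylsilane | C=Cc1ccc(O[Si](C)(C)C(C)(C)C)c(OC)c1 | intermediate
11 | trimethyl orthoformate | COC(OC)OC | starting material
12 | dimethyl acetal of 8 (not isolated) | C=CC(C)(C)c1c(O[Si](C)(C)C(C)(C)C)cc(O)c(C(OC)OC)c1O[Si](C)(C)C(C)(C)C | intermediate
13 | methoxy ortho-quinone methide cation, O-methyl oxocarbenium form of 8 (not isolated) | C=CC(C)(C)c1c(O[Si](C)(C)C(C)(C)C)cc(O)c(C=[O+]C)c1O[Si](C)(C)C(C)(C)C | intermediate
14 | (2S,4S)-4-methoxy-5,7-bis[(tert-butyldimethylsilyl)oxy]-2-{4-[(tert-butyldimethylsilyl)oxy]-3-methoxyphenyl}-6-(2-methylbut-3-en-2-yl)chromane (2,4-cis) | C=CC(C)(C)c1c(O[Si](C)(C)C(C)(C)C)cc2c(c1O[Si](C)(C)C(C)(C)C)[C@@H](OC)C[C@@H](c1ccc(O[Si](C)(C)C(C)(C)C)c(OC)c1)O2 | intermediate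
15 | (2S)-C4 hemiketal, 4-hydroxy-4-methoxy analogue of 14 (C4 undefined, not isolated) | C=CC(C)(C)c1c(O[Si](C)(C)C(C)(C)C)cc2c(c1O[Si](C)(C)C(C)(C)C)C(O)(OC)C[C@@H](c1ccc(O[Si](C)(C)C(C)(C)C)c(OC)c1)O2 | intermediate
16 | (2S)-5,7-bis[(tert-butyldimethylsilyl)oxy]-2-{4-[(tert-butyldimethylsilyl)oxy]-3-methoxyphenyl}-6-(2-methylbut-3-en-2-yl)chroman-4-one | C=CC(C)(C)c1c(O[Si](C)(C)C(C)(C)C)cc2c(c1O[Si](C)(C)C(C)(C)C)C(=O)C[C@@H](c1ccc(O[Si](C)(C)C(C)(C)C)c(OC)c1)O2 | intermediate
17 | (2S)-5,7-dihydroxy-2-(4-hydroxy-3-methoxyphenyl)-6-(2-methylbut-3-en-2-yl)chroman-4-one | C=CC(C)(C)c1c(O)cc2c(c1O)C(=O)C[C@@H](c1ccc(O)c(OC)c1)O2 | target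

Total step count: 9
Longest linear sequence: 8 (steps 1–5, 7, 8, 9)

Steps most likely to fail

**1. Step 7.**
- What may go wrong: weak facial discrimination by the counter-anion, acid-triggered oligomerisation of the styrene, sluggish capture of a strongly stabilised cation, or reversible ionisation of the O1–C2 bond that erodes the C2 configuration.
- Fallback: stereocontrol is moved from catalysis to resolution.
- Setting out from 8, 10 and 11, the known achiral three-component cycloaddition with Sc(OTf)3 (10 mol %, CH2Cl2, 0 °C) should give, after removal of any trans isomer on silica, the racemic 2,4-cis 4-methoxyflavan F1.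
- Preparative HPLC on an amylose tris(3,5-dimethylphenylcarbamate) phase then separates 14 from its (2R,4R)-enantiomer F2.
- The route is rejoined at 14.

**2. Step 8.**
- What may go wrong: slow hydride transfer if the peri silyl ether forces C4–H into the plane of ring A, competing hydride loss from C2–H, or further dehydrogenation of ring C.
- Fallback: a redox-neutral exchange followed by an alcohol oxidation.
- Setting out from 14, PPTS in THF–water at rt replaces the very labile benzylic methoxy group by hydroxyl to give the (2S)-flavan-4-ol F3 as a mixture of C4 epimers.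
- Dess–Martin periodinane with NaHCO3 in CH2Cl2 at 0 °C leads back to 16.

**3. Step 3.**
- What may go wrong: shielding of C3 by the neighbouring silyl ether slows the [3,3] shift. Heterolysis of the allylic C–O bond with loss of the prenyl group, favoured by the para formyl group, or reorganisation of the ortho-allylphenol on long heating then takes over.
- Fallback: the sigmatropic step is run on a formyl-free ring whose silyl ethers can turn away, and the formyl carbon is added last.
- Setting out from 2 and commercial phloroglucinol, TBSCl (2 equiv) and imidazole give 3,5-bis[(tert-butyldimethylsilyl)oxy]phenol F4.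
- Mitsunobu coupling with 2 gives its prenyl ether F5.
- Claisen rearrangement (PhNEt2, 170 °C, shortest possible time) gives 2-(2-methylbut-3-en-2-yl)-3,5-bis[(tert-butyldimethylsilyl)oxy]phenol F6.
- Silylation (TBSCl, imidazole, DMF) gives the symmetric tris-silyl ether F7.
- KHF2 in MeOH removes the silyl group para to the side chain, the only one without a bulky neighbour, to give 4-(2-methylbut-3-en-2-yl)-3,5-bis[(tert-butyldimethylsilyl)oxy]phenol F8.
- Magnesium-mediated ortho-formylation (MgCl2, Et3N, paraformaldehyde, MeCN, reflux) at either of the two equivalent ortho carbons leads back to 8.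

Further compounds
F1 | step 7 | racemic 2,4-cis 4-methoxy-5,7-bis[(tert-butyldimethylsilyl)oxy]-2-{4-[(tert-butyldimethylsilyl)oxy]-3-methoxyphenyl}-6-(2-methylbut-3-en-2-yl)chromane | C=CC(C)(C)c1c(O[Si](C)(C)C(C)(C)C)cc2c(c1O[Si](C)(C)C(C)(C)C)C(OC)CC(c1ccc(O[Si](C)(C)C(C)(C)C)c(OC)c1)O2
F2 | step 7 | (2R,4R)-enantiomer of 14 | C=CC(C)(C)c1c(O[Si](C)(C)C(C)(C)C)cc2c(c1O[Si](C)(C)C(C)(C)C)[C@H](OC)C[C@H](c1ccc(O[Si](C)(C)C(C)(C)C)c(OC)c1)O2
F3 | step 8 | (2S)-5,7-bis[(tert-butyldimethylsilyl)oxy]-2-{4-[(tert-butyldimethylsilyl)oxy]-3-methoxyphenyl}-6-(2-methylbut-3-en-2-yl)chroman-4-ol (C4 epimers) | C=CC(C)(C)c1c(O[Si](C)(C)C(C)(C)C)cc2c(c1O[Si](C)(C)C(C)(C)C)C(O)C[C@@H](c1ccc(O[Si](C)(C)C(C)(C)C)c(OC)c1)O2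
F4 | step 3 | 3,5-bis[(tert-butyldimethylsilyl)oxy]phenol | Oc1cc(O[Si](C)(C)C(C)(C)C)cc(O[Si](C)(C)C(C)(C)C)c1
F5 | step 3 | 1,3-bis[(tert-butyldimethylsilyl)oxy]-5-[(3-methylbut-2-en-1-yl)oxy]benzene | CC(C)=CCOc1cc(O[Si](C)(C)C(C)(C)C)cc(O[Si](C)(C)C(C)(C)C)c1
F6 | step 3 | 2-(2-methylbut-3-en-2-yl)-3,5-bis[(tert-butyldimethylsilyl)oxy]phenol | C=CC(C)(C)c1c(O)cc(O[Si](C)(C)C(C)(C)C)cc1O[Si](C)(C)C(C)(C)C
F7 | step 3 | 2-(2-methylbut-3-en-2-yl)-1,3,5-tris[(tert-butyldimethylsilyl)oxy]benzene | C=CC(C)(C)c1c(O[Si](C)(C)C(C)(C)C)cc(O[Si](C)(C)C(C)(C)C)cc1O[Si](C)(C)C(C)(C)C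
F8 | step 3 | 4-(2-methylbut-3-en-2-yl)-3,5-bis[(tert-butyldimethylsilyl)oxy]phenol | C=CC(C)(C)c1c(O[Si](C)(C)C(C)(C)C)cc(O)cc1O[Si](C)(C)C(C)(C)C
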